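**Retrosynthetic overview**
1. Labels: ring A = acetyl-bearing chromene (O1, C2, C3, C4, C4a, C5–C8, C8a), ring B = dimethoxychromene (primed atoms), C* = the CH(CH3) carbon. Feature: C3 of the C3=C4 alkene of ring A carries C* and its methyl carbon; one oxidation level higher this is the conjugated diene C4=C3–C*(=CH2), a cycloalkene bearing a 1-substituted vinyl group, which is the product type of a ring-closing enyne metathesis.
2. The pyran of ring B (O1'–C2' and C4'–C4a' bonds) is cut last, to a phenol para to C* plus 3-methylbut-2-enal; the C*–H bond is cut back to the diene through the para-quinone methide of that phenol.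
3. The pyran of ring A (C3–C4 bond and C*=CH2) is cut by enyne metathesis to an ortho-vinylaryl 1,1-dimethylpropargyl ether whose alkyne carries the ring B aryl group.
4. The enyne comes from a Sonogashira union of alkyne ether 7 (acetophenone 1: iodination, vinylation, copper-catalysed O-propargylation) with aryl iodide 11 (3,5-dimethoxyphenol: silylation, lithiation–iodination).
5. Ring order: both benzene rings are bought; pyran of ring A in step 7; pyran of ring B in step 10.

Key step: step 7

Assumption: the target centre is (S) (aryl > chromen-3-yl > CH3 > H); the sense of induction of the phosphoric acid in step 9 cannot be predicted for this substrate, so the TRIP enantiomer that gives the (S) centre is chosen by a test reaction.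

**Route**

Step 1
Reactants: 1 2',4'-dihydroxy-6'-methoxyacetophenone
Product: 2 2',4'-dihydroxy-3'-iodo-6'-methoxyacetophenone
Conditions: I2 (1.0 equiv), NaHCO3, THF/H2O, 0 °C
Reagents that add atoms: iodine, [I][I]
Why: Electrophilic aromatic iodination of the phenolate should take place at C3', the carbon flanked by both hydroxyls and the most nucleophilic and least hindered site of this phloroglucinol-type ring (the behaviour of resorcinols under iodine and bicarbonate), while the weak base leaves the methyl ketone alone.

Step 2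
Reactants: 2 2',4'-dihydroxy-3'-iodo-6'-methoxyacetophenone; 3 vinylboronic acid pinacol ester
Product: 4 3'-ethenyl-2',4'-dihydroxy-6'-methoxyacetophenone
Conditions: PdCl2(dppf) (5 mol%), K2CO3, 1,4-dioxane/H2O, 80 °C
Reagents that add atoms: none
Why: Suzuki–Miyaura coupling of the aryl iodide with the vinylboronate tolerates free phenols and the ketone and places the vinyl group, the future C4 and the site of the ring-closing carbene, between the two hydroxyls.

Step 3
Reactants: 4 3'-ethenyl-2',4'-dihydroxy-6'-methoxyacetophenone; 5 2-methylbut-3-yn-2-ol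
Product: 7 3'-ethenyl-2'-hydroxy-6'-methoxy-4'-[(2-methylbut-3-yn-2-yl)oxy]acetophenone, via propargyl trifluoroacetate 6 (not isolated)
Conditions: 5, (CF3CO)2O, DBU, MeCN, −5 °C; then 4, DBU, CuCl2·2H2O (0.5 mol%), MeCN, −5 to 0 °C
Reagents that add atoms: none
Why: Copper-catalysed propargylic substitution (copper acetylide/allenylidene pathway) of the trifluoroacetate by the more acidic, non-chelated 4'-phenoxide should give the tertiary aryl propargyl ether, the 2'-hydroxyl being held back by its hydrogen bond to the acetyl group and by its two ortho substituents.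

Step 4
Reactants: 8 3,5-dimethoxyphenol
Product: 9 (3,5-dimethoxyphenoxy)tri(propan-2-yl)silane
Conditions: NaH, THF, 0 °C; then i-Pr3SiCl, 0 °C to rt
Reagents that add atoms: chlorotri(propan-2-yl)silane, CC(C)[Si](Cl)(C(C)C)C(C)C
Why: O-Silylation of the sodium phenoxide gives a bulky, base-stable triisopropylsilyl ether that masks the phenol for the lithiation and the two metal-catalysed steps that follow.

Step 5
Reactants: 9 (3,5-dimethoxyphenoxy)tri(propan-2-yl)silane
Product: 11 (4-iodo-3,5-dimethoxyphenoxy)tri(propan-2-yl)silane, via aryllithium 10 (not isolated)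
Conditions: n-BuLi, THF, 0 °C to rt; then I2, THF, −78 °C to rt
Reagents that add atoms: iodine, [I][I]
Why: Directed ortho-metalation occurs at the carbon between the two methoxy groups (the cooperative and most acidic site, the bulky silyloxy group being a poor director), and the iodine quench fixes the iodide para to the masked phenol, a position that direct iodination of the free phenol would not deliver cleanly.

Step 6
Reactants: 7 3'-ethenyl-2'-hydroxy-6'-methoxy-4'-[(2-methylbut-3-yn-2-yl)oxy]acetophenone; 11 (4-iodo-3,5-dimethoxyphenoxy)tri(propan-2-yl)silane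
Product: 12 4'-[(4-{2,6-dimethoxy-4-[tri(propan-2-yl)silyloxy]phenyl}-2-methylbut-3-yn-2-yl)oxy]-3'-ethenyl-2'-hydroxy-6'-methoxyacetophenone
Conditions: PdCl2(PPh3)2 (5 mol%), CuI (10 mol%), Et3N, THF, 55 °C, degassed
Reagents that add atoms: none
Why: Sonogashira coupling of the terminal alkyne with the aryl iodide runs below the temperature of the propargyl Claisen rearrangement and faster than a Heck reaction at the styrene, and aryl iodides with two ortho methoxy groups are competent partners at moderate temperature.

Step 7
Reactants: 12 4'-[(4-{2,6-dimethoxy-4-[tri(propan-2-yl)silyloxy]phenyl}-2-methylbut-3-yn-2-yl)oxy]-3'-ethenyl-2'-hydroxy-6'-methoxyacetophenone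
Product: 13 1-{3-[1-(2,6-dimethoxy-4-{[tri(propan-2-yl)silyl]oxy}phenyl)ethenyl]-5-hydroxy-7-methoxy-2,2-dimethyl-2H-chromen-6-yl}ethan-1-one
Conditions: second-generation Grubbs catalyst RuCl2(=CHPh)(PCy3)(H2IMes) (10 mol%), ethylene (1 atm), toluene, 80 °C
Reagents that add atoms: none
Why: The ruthenium methylidene maintained by ethylene exchanges with the styrene vinyl group to give the aryl carbene at C4, which adds [2+2] across the tethered alkyne with C4 bonding to the proximal alkyne carbon C3; opening of the ruthenacyclobutene forms the C3=C4 bond and a new carbene on C*, which ethylene caps as the exocyclic CH2 while returning the methylidene, so the step is a net isomerisation. The closest known reaction is the ring-closing enyne metathesis of 2-vinylphenyl propargyl ethers to 3-(1-substituted vinyl)-2H-chromenes under ethylene. The pyran of ring A (O1, C2, C3, C4, C4a, C8a) closes in the exo mode; endo closure would need a seven-membered ring. No stereocentre is formed. The step needs initiation at the alkene and exo closure: the monosubstituted vinyl group is the only unhindered π-bond, ethylene suppresses alkyne-first pathways and stilbene formation, and the four-atom tether with its gem-dimethyl group at C2 (Thorpe–Ingold effect) holds the carbene next to C3. The acetyl group, the chelated C5 hydroxyl and the silyl ether are inert to the carbene, and 80 °C stays below the propargyl Claisen rearrangement.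

Step 8
Reactants: 13 1-{3-[1-(2,6-dimethoxy-4-{[tri(propan-2-yl)silyl]oxy}phenyl)ethenyl]-5-hydroxy-7-methoxy-2,2-dimethyl-2H-chromen-6-yl}ethan-1-one
Product: 14 1-{5-hydroxy-3-[1-(4-hydroxy-2,6-dimethoxyphenyl)ethenyl]-7-methoxy-2,2-dimethyl-2H-chromen-6-yl}ethan-1-one
Conditions: Bu4NF, AcOH, THF, 0 °C
Reagents that add atoms: none
Why: Fluoride cleaves the aryl silyl ether (desilylation), and the acetic acid buffer should keep the liberated, sensitive 4-hydroxystyrene-type diene from oligomerising.

Step 9
Reactants: 14 1-{5-hydroxy-3-[1-(4-hydroxy-2,6-dimethoxyphenyl)ethenyl]-7-methoxy-2,2-dimethyl-2H-chromen-6-yl}ethan-1-one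
Product: 16 1-{5-hydroxy-3-[(1S)-1-(4-hydroxy-2,6-dimethoxyphenyl)ethyl]-7-methoxy-2,2-dimethyl-2H-chromen-6-yl}ethan-1-one, via para-quinone methide 15 (not isolated)
Conditions: TRIP [3,3'-bis(2,4,6-triisopropylphenyl)-1,1'-binaphthyl-2,2'-diyl hydrogen phosphate] (10 mol%, the antipode that gives (S)-16), Hantzsch ester (diethyl 2,6-dimethyl-1,4-dihydropyridine-3,5-dicarboxylate, 1.5 equiv), toluene, 40 °C, argon
Reagents that add atoms: none
Why: Proposed new method: the phosphoric acid protonates the terminal CH2 of the 1-arylvinyl group while taking the ring B phenol proton, giving para-quinone methide 15 with C* as its δ-carbon; the phosphate then bridges the quinone methide oxygen and the N–H of the Hantzsch ester, and hydride should be delivered to one face of C* inside this chiral ion-paired assembly (1,6-addition), which restores the arene and sets the (S) centre under catalyst control; the chromene alkene is forced out of the quinone methide plane by the C2 gem-dimethyl group and the flanking methoxy groups, which should disfavour vinylogous 1,8-delivery at C4, and the C5 hydroxyl stays chelated to the acetyl group; the closest known reaction type is the chiral phosphoric acid-catalysed transfer hydrogenation of hydroxy-substituted 1,1-diarylethylenes through quinone methides.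

Step 10
Reactants: 16 1-{5-hydroxy-3-[(1S)-1-(4-hydroxy-2,6-dimethoxyphenyl)ethyl]-7-methoxy-2,2-dimethyl-2H-chromen-6-yl}ethan-1-one; 17 3-methylbut-2-enal
Product: 18 1-{3-[(1S)-1-(5,7-dimethoxy-2,2-dimethyl-2H-chromen-6-yl)ethyl]-5-hydroxy-7-methoxy-2,2-dimethyl-2H-chromen-6-yl}ethan-1-one (CNP0303487.1)
Conditions: ethylenediammonium diacetate (20 mol%), toluene, 110 °C
Reagents that add atoms: none
Why: Amine-salt-catalysed Knoevenagel-type condensation of the enal ortho to the only phenol with a free ortho carbon gives an ortho-quinone methide dienone that closes by oxa-6π electrocyclisation to the pyran of ring B (formal [3+3] chromene annulation); the two ortho positions are equivalent by rotation about the C*–aryl bond, the C5 hydroxyl of ring A has no free ortho carbon, and the near-neutral conditions do not touch C*.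

**Compound list**
1 | 2',4'-dihydroxy-6'-methoxyacetophenone | CC(=O)c1c(O)cc(O)cc1OC | starting material
2 | 2',4'-dihydroxy-3'-iodo-6'-methoxyacetophenone | CC(=O)c1c(O)c(I)c(O)cc1OC | intermediate
3 | vinylboronic acid pinacol ester (2-ethenyl-4,4,5,5-tetramethyl-1,3,2-dioxaborolane) | C=CB1OC(C)(C)C(C)(C)O1 | starting material
4 | 3'-ethenyl-2',4'-dihydroxy-6'-methoxyacetophenone | CC(=O)c1c(O)c(C=C)c(O)cc1OC | intermediate
5 | 2-methylbut-3-yn-2-ol | CC(C)(O)C#C | starting material
6 | 2-methylbut-3-yn-2-yl trifluoroacetate | CC(C)(OC(=O)C(F)(F)F)C#C | intermediate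
7 | 3'-ethenyl-2'-hydroxy-6'-methoxy-4'-[(2-methylbut-3-yn-2-yl)oxy]acetophenone | CC(=O)c1c(OC)cc(OC(C)(C)C#C)c(C=C)c1O | intermediate
8 | 3,5-dimethoxyphenol | COc1cc(O)cc(OC)c1 | starting material
9 | (3,5-dimethoxyphenoxy)tri(propan-2-yl)silane | COc1cc(O[Si](C(C)C)(C(C)C)C(C)C)cc(OC)c1 | intermediate
10 | {2,6-dimethoxy-4-[tri(propan-2-yl)silyloxy]phenyl}lithium | [Li]c1c(OC)cc(O[Si](C(C)C)(C(C)C)C(C)C)cc1OC | intermediate
11 | (4-iodo-3,5-dimethoxyphenoxy)tri(propan-2-yl)silane | COc1cc(O[Si](C(C)C)(C(C)C)C(C)C)cc(OC)c1I | intermediate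
12 | 4'-[(4-{2,6-dimethoxy-4-[tri(propan-2-yl)silyloxy]phenyl}-2-methylbut-3-yn-2-yl)oxy]-3'-ethenyl-2'-hydroxy-6'-methoxyacetophenone | CC(=O)c1c(OC)cc(OC(C)(C)C#Cc2c(OC)cc(O[Si](C(C)C)(C(C)C)C(C)C)cc2OC)c(C=C)c1O | intermediate
13 | 1-{3-[1-(2,6-dimethoxy-4-{[tri(propan-2-yl)silyl]oxy}phenyl)ethenyl]-5-hydroxy-7-methoxy-2,2-dimethyl-2H-chromen-6-yl}ethan-1-one | CC(=O)c1c(OC)cc2OC(C)(C)C(=Cc2c1O)C(=C)c1c(OC)cc(O[Si](C(C)C)(C(C)C)C(C)C)cc1OC | intermediate
14 | 1-{5-hydroxy-3-[1-(4-hydroxy-2,6-dimethoxyphenyl)ethenyl]-7-methoxy-2,2-dimethyl-2H-chromen-6-yl}ethan-1-one | CC(=O)c1c(OC)cc2OC(C)(C)C(=Cc2c1O)C(=C)c1c(OC)cc(O)cc1OC | intermediate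
15 | 4-[1-(6-acetyl-5-hydroxy-7-methoxy-2,2-dimethyl-2H-chromen-3-yl)ethylidene]-3,5-dimethoxycyclohexa-2,5-dien-1-one | O=C1C=C(OC)C(=C(C)C2=Cc3c(O)c(C(C)=O)c(OC)cc3OC2(C)C)C(OC)=C1 | intermediate
16 | 1-{5-hydroxy-3-[(1S)-1-(4-hydroxy-2,6-dimethoxyphenyl)ethyl]-7-methoxy-2,2-dimethyl-2H-chromen-6-yl}ethan-1-one | COc1cc2c(c(O)c1C(C)=O)C=C([C@H](C)c1c(OC)cc(O)cc1OC)C(C)(C)O2 | intermediate
17 | 3-methylbut-2-enal | CC(C)=CC=O | starting material
18 | 1-{3-[(1S)-1-(5,7-dimethoxy-2,2-dimethyl-2H-chromen-6-yl)ethyl]-5-hydroxy-7-methoxy-2,2-dimethyl-2H-chromen-6-yl}ethan-1-one | COc1cc2c(c(O)c1C(C)=O)C=C([C@H](C)c1c(OC)cc3c(c1OC)C=CC(C)(C)O3)C(C)(C)O2 | target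

**Step count**
Total steps: 10. Longest linear sequence: 8 (steps 1, 2, 3, 6, 7, 8, 9, 10); steps 4 and 5 form the side branch.

**Steps most likely to fail**

Step 9. Hydride may be delivered to the wrong terminus of the vinylogous quinone methide (C4 instead of C*), which would leave no stereocentre. The quinone methide may also form slowly or react with poor facial selectivity, because the two methoxy groups flanking C* twist it. The fallback uses known chemistry, sets out from 14 and comes back at 16. Homogeneous hydrogenation with RhCl(PPh3)3 (H2, 5 bar, benzene/EtOH, 40 °C) reduces 1,1-disubstituted alkenes in preference to trisubstituted ones and should saturate only the exocyclic methylene, giving the racemic phenol F1. Preparative HPLC on a chiral stationary phase (amylose tris(3,5-dimethylphenylcarbamate), hexane/2-propanol) then separates the (S) enantiomer, which is 16 and goes on to step 10, from the (R) enantiomer F2.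

Step 7. The carbene may fail to add across the alkyne, which is flanked by a quaternary carbon and a doubly ortho-substituted aryl group. The catalyst would then be lost to styrene dimerisation or rest as the chelated ortho-alkoxybenzylidene. The fallback sets out from 7 (with aryllithium 10 of step 5 as the source of the aryl partner) and comes back at 16, bypassing steps 6 to 9. The ring-closing enyne metathesis is run on the unhindered terminal alkyne of 7 (same catalyst, ethylene, toluene, 60 °C), the best-documented form of this cyclisation, to give the 3-vinylchromene F3. The aryl group is then attached to C* after ring closure, together with the hydrogen. The boronic acid F4 is made from 10 (B(OMe)3, THF, −78 °C, then aqueous NH4Cl). A nickel hydride-catalysed enantioselective Markovnikov 1,2-hydroarylation of the terminal alkene of the 1-aryl-1,3-diene F3 with F4 (Ni(cod)2, chiral bisoxazoline or spiro aminophosphine ligand, alcohol as hydrogen source) should give the silyl ether F5, with C3=C4 kept in conjugation with ring A. Bu4NF/AcOH as in step 8 then gives 16.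

Step 1. Iodination may occur at C5' next to the methoxy group, or at both free ring positions. The fallback sets out from 1 and comes back at 2. The non-chelated 4'-hydroxyl is silylated (t-BuMe2SiCl, imidazole, DMF) to the 4'-silyl ether F6. The one remaining free hydroxyl then directs iodination to its ortho carbon C3' (benzyltrimethylammonium dichloroiodate, NaHCO3, CH2Cl2/MeOH), the selectivity established for 2'-hydroxy-4',6'-dialkoxyacetophenones, to give the 3'-iodide F7. Bu4NF/AcOH in THF returns 2.

**Further compounds**
F1 | step 9 | racemic 1-{5-hydroxy-3-[1-(4-hydroxy-2,6-dimethoxyphenyl)ethyl]-7-methoxy-2,2-dimethyl-2H-chromen-6-yl}ethan-1-one | COc1cc2c(c(O)c1C(C)=O)C=C(C(C)c1c(OC)cc(O)cc1OC)C(C)(C)O2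
F2 | step 9 | 1-{5-hydroxy-3-[(1R)-1-(4-hydroxy-2,6-dimethoxyphenyl)ethyl]-7-methoxy-2,2-dimethyl-2H-chromen-6-yl}ethan-1-one | COc1cc2c(c(O)c1C(C)=O)C=C([C@@H](C)c1c(OC)cc(O)cc1OC)C(C)(C)O2
F3 | step 7 | 1-(3-ethenyl-5-hydroxy-7-methoxy-2,2-dimethyl-2H-chromen-6-yl)ethan-1-one | CC(=O)c1c(OC)cc2OC(C)(C)C(C=C)=Cc2c1O
F4 | step 7 | {2,6-dimethoxy-4-[tri(propan-2-yl)silyloxy]phenyl}boronic acid | COc1cc(O[Si](C(C)C)(C(C)C)C(C)C)cc(OC)c1B(O)O
F5 | step 7 | 1-{3-[(1S)-1-(2,6-dimethoxy-4-{[tri(propan-2-yl)silyl]oxy}phenyl)ethyl]-5-hydroxy-7-methoxy-2,2-dimethyl-2H-chromen-6-yl}ethan-1-one | COc1cc2c(c(O)c1C(C)=O)C=C([C@H](C)c1c(OC)cc(O[Si](C(C)C)(C(C)C)C(C)C)cc1OC)C(C)(C)O2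
F6 | step 1 | 4'-[tert-butyl(dimethyl)silyloxy]-2'-hydroxy-6'-methoxyacetophenone | CC(=O)c1c(O)cc(O[Si](C)(C)C(C)(C)C)cc1OC
F7 | step 1 | 4'-[tert-butyl(dimethyl)silyloxy]-2'-hydroxy-3'-iodo-6'-methoxyacetophenone | CC(=O)c1c(O)c(I)c(O[Si](C)(C)C(C)(C)C)cc1OC
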